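## Analysis of the target

Compound 22 is a naphthalene-1,4-dione. Ring B is the quinone (carbonyls at C1 and C4, side chain on C2, hydrogen on C3). Ring A is benzenoid, with a methoxy group on C5 (peri to the C4 carbonyl) and a hydroxyl on C8 that is hydrogen-bonded to the C1 carbonyl. The C2 substituent is a six-carbon chain: C1' is a secondary carbinol carbon esterified with 3-methylbut-2-enoic acid, C2' is a methylene group, and C3'=C4' is a trisubstituted alkene with two methyl groups on C4'. C1' is the only stereocenter and is S; with no second stereocenter to relay from, it must be set by a reagent or a catalyst. The sensitive groups are: the quinone (base, nucleophiles, reductants; a reduced ring B next to the C1' acyloxy group can expel the carboxylate through a quinone methide); the C3'=C4' alkene, which under acid can be captured by the C1' oxygen; and the senecioate, whose double bond can slip out of conjugation. The difficulty is twofold. Three different oxygen functions (quinone at C1/C4, methyl ether at C5, phenol at C8) must be placed without ambiguity on a core whose oxygenation pattern is symmetric, with the chain on C2 and not C3. A lone benzylic stereocenter must also be made next to an electron-rich ring. The strategy rests on the array C2(aryl)–C1'H(O)–C2'H2–C3'=C4'. A heteroatom-bearing carbon bonded to an aryl carbon on one side and, through one methylene, to an alkenyl carbon on the other is what forms when an aryl group shifts from boron to the α-carbon of a B-vinyl group while palladium delivers an alkenyl group to the β-carbon; the C–B bond then stands in for the C–O bond.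

## Retrosynthetic reasoning

The acyl–oxygen bond of the C1' ester is cut last, giving quinone alcohol 20 and acid 21. In 20 the C1' hydroxyl is the only hydroxyl that is neither chelated nor peri-hindered, so it can be acylated selectively. Acylating at the very end also means that no reduced ring B ever sits next to a C1' carboxylate leaving group.

Ring B of 20 is traced back to a silyl-protected hydroquinone, carbinol 18, through the free triol 19. All three Si–O bonds are cut in one operation and aerobic oxidation follows. Because C5 is a methyl ether, only ring B can become a quinone, so no oxidative demethylation and no choice between the rings arises. Any silyl shift towards the carbinol oxygen at an earlier stage is harmless, since all silicon is removed here.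

The C1'–O bond of 18 is taken back to the C1'–B bond of boronate 17. Oxidation of a C–B bond proceeds with retention, so the configuration of 17 is that of the target.

Boronate 17 is cut at two bonds at once, C2–C1' and C2'–C3', into aryl boronate 11, vinyllithium 13 and alkenyl triflate 15, which meet through ate complex 16. These are the two bonds flanking the two-carbon unit C1'–C2'. Cutting there reduces the chain to a vinyl group and a four-carbon alkenyl electrophile with no stereochemistry of its own, and puts the creation of C1' into the bond-forming step. The forward reaction must make both bonds and set C1' by the catalyst alone.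

Triflate 15 comes from aldehyde 14 by trapping its enol form. Vinyllithium 13 is made from stannane 12 by tin–lithium exchange so that no halide ions accompany it into the key step, where they would occupy the vacant site on palladium.

The C2–B bond of 11 is cut back to the C2–Br bond of bromide 10. The silicon groups of 10 are removed to give triol 8 (through silylene naphthol 9), and 8 is the reduced form of bromoquinone 7. The peri oxygens on C1 and C8 are tied by one silicon atom because two separate bulky silyl groups cannot sit side by side there; the C4 oxygen takes an ordinary silyl group.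

In 7 the C8–O bond is cut, leading to 5 through trifluoroacetate 6. The C1 carbonyl is the natural handle for placing oxygen on the only peri C–H bond. Quinone 5 goes back through phenol 4 and acetate 3 to diacetate 2 and the symmetric diol 1. The oxidative bromination of 2 fixes the position of bromine relative to the C5 oxygen, and thereby C2 against C3, in one step.

## Alternatives that were turned down

Alternative 1: Ring A is disconnected at C8–C8a and C4a–C5, i.e. into a ring-B aryne and a furan. Forward, bromoarene A1 carries ring B as a 1,4-dimethoxybenzene with the S side chain already in place, its C1' oxygen joined through an Si(iPr)2–O–Si(iPr)2 tether to the 2-oxygen of a furan. LiN(iPr)2 removes HBr, the strained triple bond is trapped by the tethered furan in an intramolecular (4+2) cycloaddition, and the oxygen bridge opens to naphthol A2.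
- For: the tether fixes the orientation of the two partners, so in A2 the C5 oxygen is free and the C8 oxygen is masked from the start. On this point it is stronger than the chosen route, which differentiates C8 by a late C–H oxygenation.
- Against: the stereocenter must exist before the key step, so a separate asymmetric step is still needed. The benzylic, oxygen-bearing C1'–H is exposed to a strong amide base. The cycloaddition passes through a ten-membered tether ring. The unsymmetrical disiloxane needs two different Si–O bonds made in order.
- Against, decisive: ring B ends as a dimethyl ether, so the quinone must be made by oxidative demethylation when ring A (C5 methoxy para to C8 hydroxyl) is the more easily oxidized ring. The oxidation level of the wrong ring is therefore at risk.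
- Comparison: the chosen strategy makes C1' and the chain in one catalytic step and unveils ring B by desilylation, with no oxidant that could choose ring A.

Alternative 2: Ring B is disconnected at C2=C3. Forward, diene A3 (a benzene ring with two neighbouring carbinol arms, one vinyl and one 1,1-disubstituted alkene bearing the silylated S side chain) is closed with the second-generation Grubbs catalyst, with loss of ethylene, to the 1,4-dihydronaphthalene-1,4-diol A4.
- For: neutral conditions, the C2/C3 question is answered by construction, and the prenyl alkene cannot compete (it would close a four- or nine-membered ring).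
- Against: the alkene formed is trisubstituted and flanked by two oxygenated carbons, which slows metathesis. A4 is one dehydration away from a naphthol, which would cost a ring oxygen. Two carbinols must then be oxidized to the quinone. The two ortho arms of A3 must be installed one after the other on neighbouring carbons with the right orientation towards the C5 and C8 oxygens. The stereocenter again comes from a separate step.
- Comparison: it is longer and solves neither the stereocenter nor the ring-A differentiation in its key step. The chosen route buys the arene core from a symmetric bulk diol by substitution chemistry and spends its key step on the stereocenter.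

Alternative 3: Ring B is disconnected at C3–C4, C1–C2 and C1–C8a. Forward, chromium carbene complex A5, one of its CO ligands and the terminal alkyne A6 combine in a Dötz benzannulation to the 4-methoxy-1-naphthol A7.
- For: this is the most convergent option. The larger alkyne substituent ends next to the phenol, i.e. on C2. Ring B is born as a para-methoxyphenol that a mild oxidant converts to the quinone in preference to ring A. The step count is comparable to or slightly below that of the chosen route. On convergence and on the ring-B oxidation level it is as strong or stronger.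
- Against: chromium is used stoichiometrically. An ortho-methoxyaryl carbene with a bulky propargylic silyl ether invites the usual side channels (cyclobutenone, indene). The chiral alkyne A6 must come from an asymmetric alkynylation or ynone reduction of a β,γ-unsaturated carbonyl precursor that isomerizes readily into conjugation. The stereocenter is therefore made in a separate step on an awkward substrate.
- Comparison: the chosen strategy creates C1' catalytically from three achiral components in the same step that builds the chain, and gives either enantiomer by exchanging the ligand. It does use tin once, to make 13 free of halide.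

Key step: step 11

Assumption: the sense of induction is taken from the aryl-migration precedent, in which the (Sp,Sp)-MandyPhos ligand leads to the R carbinol series. The (Rp,Rp) ligand is therefore specified for the S series; if a trial on a simple aryl boronate shows the opposite sense, the other ligand enantiomer is used with no other change.

## Route

Naphthalene numbering of 22 is kept for all intermediates.

Step 1
Reactants: 1 naphthalene-1,5-diol
Product: 2 naphthalene-1,5-diyl diacetate
Conditions: Ac2O, pyridine, DMAP (cat.), rt
Reagents that add atoms: acetic anhydride CC(=O)OC(C)=O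
Why: Plain O-acetylation of both naphthols (nucleophilic acyl substitution under DMAP catalysis); the acetates temper the rings for the controlled oxidation that follows.

Step 2
Reactants: 2 naphthalene-1,5-diyl diacetate
Product: 3 5-acetoxy-2-bromonaphthalene-1,4-dione
Conditions: N-bromosuccinimide (4 equiv), AcOH/H2O, 60 °C
Reagents that add atoms: N-bromosuccinimide O=C1CCC(=O)N1Br; water O
Why: Oxidative bromination of an aryl acetate: bromination ortho and para to the C1 acetoxy group, then hydrolytic oxidation of that ring, should leave bromine on C2 next to the carbonyl that derives from the acetoxy-bearing carbon, with the surviving acetate peri to the new C4 carbonyl. This is the established reactivity pattern for 1,5-diacyloxynaphthalenes and fixes C2 against C3.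

Step 3
Reactants: 3 5-acetoxy-2-bromonaphthalene-1,4-dione
Product: 4 2-bromo-5-hydroxynaphthalene-1,4-dione
Conditions: H2SO4 (cat.), EtOH, reflux
Reagents that add atoms: none
Why: Acid-catalysed transesterification removes the aryl acetate; acid is used because hydroxide or alkoxide would displace the vinylogous acyl bromide at C2.

Step 4
Reactants: 4 2-bromo-5-hydroxynaphthalene-1,4-dione
Product: 5 2-bromo-5-methoxynaphthalene-1,4-dione
Conditions: MeI, Ag2O, CH2Cl2, rt, dark
Reagents that add atoms: iodomethane CI
Why: Purdie-type O-methylation alkylates the chelated peri phenol under neutral conditions, so no addition–elimination occurs at the bromoquinone.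

Step 5
Reactants: 5 2-bromo-5-methoxynaphthalene-1,4-dione
Product: 7 2-bromo-8-hydroxy-5-methoxynaphthalene-1,4-dione, via quinone C8 trifluoroacetate 6 (not isolated)
Conditions: [RuCl2(p-cymene)]2 (5 mol%), PhI(OCOCF3)2, CF3CO2H/(CF3CO)2O, 80 °C; then aq NaHCO3, THF, rt
Reagents that add atoms: [bis(trifluoroacetoxy)iodo]benzene O=C(OI(OC(=O)C(F)(F)F)c1ccccc1)C(F)(F)F
Why: Carbonyl-directed ruthenium-catalysed C–H oxygenation: the C1 carbonyl binds ruthenium, carboxylate-assisted metalation of the only peri C–H bond (C8; C5 is blocked by the methoxy group) gives a five-membered ruthenacycle, and oxidation to tetravalent ruthenium followed by C–O reductive elimination gives trifluoroacetate 6. The ester shields the new oxygen from over-oxidation until mild hydrolysis frees the phenol, and C8 is also para to the methoxy group, so directing and electronic preferences coincide.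

Step 6
Reactants: 7 2-bromo-8-hydroxy-5-methoxynaphthalene-1,4-dione
Product: 8 2-bromo-5-methoxynaphthalene-1,4,8-triol
Conditions: Na2S2O4, EtOAc/H2O, rt, argon; dried and used at once
Reagents that add atoms: none
Why: Two-electron reduction of the quinone by dithionite in a two-phase system; the aryl bromide is not touched, and immediate silylation forestalls air oxidation and keto tautomerization of the triol.

Step 7
Reactants: 8 2-bromo-5-methoxynaphthalene-1,4,8-triol
Product: 10 2-bromo-4-(tert-butyldimethylsilyloxy)-1,8-(di-tert-butylsilanediyldioxy)-5-methoxynaphthalene, via silylene naphthol 9 (not isolated)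
Conditions: tBu2Si(OTf)2 (1.05 equiv), 2,6-lutidine, CH2Cl2, −20 to 0 °C; then TBSOTf, 0 °C to rt
Reagents that add atoms: di-tert-butylsilyl bis(trifluoromethanesulfonate) CC(C)(C)[Si](OS(=O)(=O)C(F)(F)F)(OS(=O)(=O)C(F)(F)F)C(C)(C)C; tert-butyldimethylsilyl trifluoromethanesulfonate CC(C)(C)[Si](C)(C)OS(=O)(=O)C(F)(F)F
Why: Silylene protection of a diol followed by silyl ether formation: the peri diol is the most acidic site (its monoanion is held by an internal hydrogen bond), so the bis-triflate should meet it first and close the six-membered O–Si–O ring to 9. The remaining C4 hydroxyl, which cannot reach that silicon, is then capped in the same flask.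

Step 8
Reactants: 10 2-bromo-4-(tert-butyldimethylsilyloxy)-1,8-(di-tert-butylsilanediyldioxy)-5-methoxynaphthalene
Product: 11 2-[4-(tert-butyldimethylsilyloxy)-1,8-(di-tert-butylsilanediyldioxy)-5-methoxynaphthalen-2-yl]-4,4,5,5-tetramethyl-1,3,2-dioxaborolane
Conditions: B2pin2, PdCl2(dppf) (5 mol%), KOAc, 1,4-dioxane, 90 °C
Reagents that add atoms: bis(pinacolato)diboron CC1(C)OB(OC1(C)C)B1OC(C)(C)C(C)(C)O1
Why: Miyaura borylation (oxidative addition of the aryl bromide to zerovalent palladium, acetate-assisted transmetalation, reductive elimination). KOAc leaves aryl silyl ethers intact, and no aryllithium is generated next to an O–Si bond, which could invite silyl migration to carbon.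

Step 9
Reactants: 12 tetravinylstannane
Product: 13 vinyllithium
Conditions: n-BuLi, pentane, rt, argon; solid washed with pentane, dissolved in THF, titrated
Reagents that add atoms: n-butyllithium [Li]CCCC
Why: Tin–lithium exchange gives vinyllithium free of halide, which matters because halide ions would bind the cationic palladium intermediate of step 11 and stop the metallate shift.

Step 10
Reactants: 14 2-methylpropanal
Product: 15 2-methylprop-1-en-1-yl trifluoromethanesulfonate
Conditions: Tf2O, 2,6-di-tert-butyl-4-methylpyridine, CH2Cl2, 0 °C to rt
Reagents that add atoms: trifluoromethanesulfonic anhydride O=S(=O)(OS(=O)(=O)C(F)(F)F)C(F)(F)F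
Why: Enol triflate formation from an enolizable aldehyde: O-sulfonylation of the carbonyl and loss of the α-proton to the hindered, non-nucleophilic base; no alkene geometry arises because the far carbon carries two methyl groups.

Step 11
Reactants: 11 2-[4-(tert-butyldimethylsilyloxy)-1,8-(di-tert-butylsilanediyldioxy)-5-methoxynaphthalen-2-yl]-4,4,5,5-tetramethyl-1,3,2-dioxaborolane; 13 vinyllithium; 15 2-methylprop-1-en-1-yl trifluoromethanesulfonate
Product: 17 2-{(1S)-1-[4-(tert-butyldimethylsilyloxy)-1,8-(di-tert-butylsilanediyldioxy)-5-methoxynaphthalen-2-yl]-4-methylpent-3-en-1-yl}-4,4,5,5-tetramethyl-1,3,2-dioxaborolane, via lithium vinylboronate complex 16 (not isolated)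
Conditions: 11, THF, 0 °C, 13 (1.0 equiv), then rt; Pd(OAc)2 (2 mol%), (Rp,Rp)-MandyPhos [1,1'-bis((S)-α-(dimethylamino)benzyl)-2,2'-bis(diphenylphosphino)ferrocene] (2.4 mol%), 15 (1.2 equiv), THF, 60 °C
Reagents that add atoms: none
Why: Vinyllithium 13 adds to boron of 11 to give the four-coordinate ate complex 16, whose vinyl group is now an electron-rich alkene. Oxidative addition of triflate 15 to zerovalent palladium (from Pd(OAc)2 and the diphosphine) gives a cationic alkenyl complex of divalent palladium which, triflate being non-coordinating, binds the vinyl group of 16. Binding triggers a 1,2-shift of the naphthyl group from boron to the inner vinyl carbon, anti to palladium, forming C2–C1' while the terminal carbon becomes bound to palladium, and reductive elimination then forms C2'–C3' and returns zerovalent palladium. The closest known reaction is the palladium-catalysed enantioselective conjunctive cross-coupling of vinyl boron ate complexes with aryl migrating groups and alkenyl triflates under MandyPhos ligands. No ring is closed. C1' is the only new stereocenter and is controlled by the ligand alone, whose chiral pocket selects the face of the bound vinyl group, the substrate having no stereocenter of its own. The step needs the metallate shift to win over direct transfer of the aryl or vinyl group to palladium and over β-hydride elimination; the four-coordinate boron (no empty orbital for transmetalation), the absence of halide and the wide bite angle of the ligand secure this, and the silyl ethers and the pinacol ester are inert to 13 at 0 °C. The open point is the ortho silyloxy group on the migrating carbon, which may slow ate formation and migration but should not change their course.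

Step 12
Reactants: 17 2-{(1S)-1-[4-(tert-butyldimethylsilyloxy)-1,8-(di-tert-butylsilanediyldioxy)-5-methoxynaphthalen-2-yl]-4-methylpent-3-en-1-yl}-4,4,5,5-tetramethyl-1,3,2-dioxaborolane
Product: 18 (1S)-1-[4-(tert-butyldimethylsilyloxy)-1,8-(di-tert-butylsilanediyldioxy)-5-methoxynaphthalen-2-yl]-4-methylpent-3-en-1-ol
Conditions: NaBO3·4H2O, THF/H2O, rt
Reagents that add atoms: sodium perborate tetrahydrate (NaBO3·4H2O) [Na+].[Na+].O[B-]1(O)OO[B-](O)(O)OO1
Why: Oxidation of a C–B bond: peroxide adds to boron and C1' migrates from boron to oxygen with retention, giving the S carbinol after hydrolysis. Perborate is preferred to NaOH/H2O2 because strong base with hydroperoxide would strip the aryl silyl ethers and expose the hydroquinone to oxidant, and the alkene is inert to nucleophilic peroxide.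

Step 13
Reactants: 18 (1S)-1-[4-(tert-butyldimethylsilyloxy)-1,8-(di-tert-butylsilanediyldioxy)-5-methoxynaphthalen-2-yl]-4-methylpent-3-en-1-ol
Product: 20 8-hydroxy-2-[(1S)-1-hydroxy-4-methylpent-3-en-1-yl]-5-methoxynaphthalene-1,4-dione, via naphthalenetriol 19 (not isolated)
Conditions: HF·pyridine, pyridine, THF, 0 °C to rt, argon; then EtOAc/pH 7 phosphate buffer, air, rt
Reagents that add atoms: none
Why: Fluoride cleaves all three aryl O–Si bonds (Si–F bond strength) to give triol 19, and autoxidation of this electron-rich naphthalene-1,4-diol gives the quinone. Only ring B can be oxidized to a quinone because C5 is a methyl ether, excess pyridine keeps the medium too weakly acidic to ionize C1' or cyclize onto the alkene, and any silyl shift suffered in step 12 is erased here.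

Step 14
Reactants: 20 8-hydroxy-2-[(1S)-1-hydroxy-4-methylpent-3-en-1-yl]-5-methoxynaphthalene-1,4-dione; 21 3-methylbut-2-enoic acid
Product: 22 (1S)-1-(8-hydroxy-5-methoxy-1,4-dioxo-1,4-dihydronaphthalen-2-yl)-4-methylpent-3-en-1-yl 3-methylbut-2-enoate
Conditions: DCC, DMAP (0.1 equiv), CH2Cl2, 0 °C to rt
Reagents that add atoms: none
Why: Steglich esterification: the acid is activated as the O-acylisourea and DMAP passes the acyl group to the secondary C1' hydroxyl. The C8 phenol is tied up in its hydrogen bond to the C1 carbonyl and peri-hindered, the pattern that makes side-chain acylation of chelated hydroxynaphthoquinones selective, and the C1'–O bond is not broken, so the S configuration is kept.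

## Compound list

1 | naphthalene-1,5-diol | Oc1cccc2c(O)cccc12 | starting material
2 | naphthalene-1,5-diyl diacetate | CC(=O)Oc1cccc2c(OC(C)=O)cccc12 | intermediate
3 | 5-acetoxy-2-bromonaphthalene-1,4-dione | CC(=O)Oc1cccc2c1C(=O)C=C(Br)C2=O | intermediate
4 | 2-bromo-5-hydroxynaphthalene-1,4-dione | Oc1cccc2c1C(=O)C=C(Br)C2=O | intermediate
5 | 2-bromo-5-methoxynaphthalene-1,4-dione | COc1cccc2c1C(=O)C=C(Br)C2=O | intermediate
6 | 7-bromo-4-methoxy-5,8-dioxo-5,8-dihydronaphthalen-1-yl trifluoroacetate | COc1ccc(OC(=O)C(F)(F)F)c2c1C(=O)C=C(Br)C2=O | intermediate
7 | 2-bromo-8-hydroxy-5-methoxynaphthalene-1,4-dione | COc1ccc(O)c2c1C(=O)C=C(Br)C2=O | intermediate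
8 | 2-bromo-5-methoxynaphthalene-1,4,8-triol | COc1ccc(O)c2c(O)c(Br)cc(O)c12 | intermediate
9 | 2-bromo-1,8-(di-tert-butylsilanediyldioxy)-5-methoxynaphthalen-4-ol (C1 and C8 oxygens bridged by Si(tBu)2) | COc1ccc2O[Si](C(C)(C)C)(C(C)(C)C)Oc3c(Br)cc(O)c1c23 | intermediate
10 | 2-bromo-4-(tert-butyldimethylsilyloxy)-1,8-(di-tert-butylsilanediyldioxy)-5-methoxynaphthalene | COc1ccc2O[Si](C(C)(C)C)(C(C)(C)C)Oc3c(Br)cc(O[Si](C)(C)C(C)(C)C)c1c23 | intermediate
11 | 2-[4-(tert-butyldimethylsilyloxy)-1,8-(di-tert-butylsilanediyldioxy)-5-methoxynaphthalen-2-yl]-4,4,5,5-tetramethyl-1,3,2-dioxaborolane | COc1ccc2O[Si](C(C)(C)C)(C(C)(C)C)Oc3c(B4OC(C)(C)C(C)(C)O4)cc(O[Si](C)(C)C(C)(C)C)c1c23 | intermediate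
12 | tetravinylstannane | C=C[Sn](C=C)(C=C)C=C | starting material
13 | vinyllithium | [Li]C=C | intermediate
14 | 2-methylpropanal | CC(C)C=O | starting material
15 | 2-methylprop-1-en-1-yl trifluoromethanesulfonate | CC(C)=COS(=O)(=O)C(F)(F)F | intermediate
16 | lithium [4-(tert-butyldimethylsilyloxy)-1,8-(di-tert-butylsilanediyldioxy)-5-methoxynaphthalen-2-yl](vinyl)(pinacolato)borate | [Li+].COc1ccc2O[Si](C(C)(C)C)(C(C)(C)C)Oc3c([B-]4(C=C)OC(C)(C)C(C)(C)O4)cc(O[Si](C)(C)C(C)(C)C)c1c23 | intermediate
17 | 2-{(1S)-1-[4-(tert-butyldimethylsilyloxy)-1,8-(di-tert-butylsilanediyldioxy)-5-methoxynaphthalen-2-yl]-4-methylpent-3-en-1-yl}-4,4,5,5-tetramethyl-1,3,2-dioxaborolane | COc1ccc2O[Si](C(C)(C)C)(C(C)(C)C)Oc3c([C@H](CC=C(C)C)B4OC(C)(C)C(C)(C)O4)cc(O[Si](C)(C)C(C)(C)C)c1c23 | intermediate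
18 | (1S)-1-[4-(tert-butyldimethylsilyloxy)-1,8-(di-tert-butylsilanediyldioxy)-5-methoxynaphthalen-2-yl]-4-methylpent-3-en-1-ol | COc1ccc2O[Si](C(C)(C)C)(C(C)(C)C)Oc3c([C@H](CC=C(C)C)O)cc(O[Si](C)(C)C(C)(C)C)c1c23 | intermediate
19 | 2-[(1S)-1-hydroxy-4-methylpent-3-en-1-yl]-5-methoxynaphthalene-1,4,8-triol | COc1ccc(O)c2c(O)c([C@H](CC=C(C)C)O)cc(O)c12 | intermediate
20 | 8-hydroxy-2-[(1S)-1-hydroxy-4-methylpent-3-en-1-yl]-5-methoxynaphthalene-1,4-dione | COc1ccc(O)c2c1C(=O)C=C([C@H](CC=C(C)C)O)C2=O | intermediate
21 | 3-methylbut-2-enoic acid | CC(C)=CC(=O)O | starting material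
22 | (1S)-1-(8-hydroxy-5-methoxy-1,4-dioxo-1,4-dihydronaphthalen-2-yl)-4-methylpent-3-en-1-yl 3-methylbut-2-enoate | COc1ccc(O)c2c1C(=O)C=C([C@H](CC=C(C)C)OC(=O)C=C(C)C)C2=O | target

## Step count and least certain steps

Total: 14 steps. Longest linear sequence: 12 steps (steps 1 to 8 and 11 to 14, from 1); steps 9 and 10 are one-step side branches.

Step 11 (key step). The migrating carbon carries an ortho silyloxy group and lies beside the peri-fused silylene ring. Ate formation and the aryl shift may therefore be slow, which would let the vinyl or the aryl group pass directly to palladium (plain Suzuki–Miyaura coupling with 15). Vinyllithium could also attack silicon, and the crowded migrating group could erode the facial selectivity set by the ligand. Fallback (from 11, returning at 17): a lithiation–borylation homologation, in which the stereocenter comes from a chiral diamine and not from palladium. 4-Methylpent-3-en-1-ol and N,N-diisopropylcarbamoyl chloride give 4-methylpent-3-en-1-yl N,N-diisopropylcarbamate F1. Deprotonation with s-BuLi and (+)-sparteine in Et2O at −78 °C should give the configurationally stable (1R)-1-lithio-4-methylpent-3-en-1-yl N,N-diisopropylcarbamate F2. Addition of 11 forms, with retention at carbon, the lithium boronate complex F3. Warming with MgBr2·OEt2 then drives the 1,2-shift of the naphthyl group with inversion and loss of the carbamate, which should deliver 17.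

Step 5. The hot, acidic oxidizing medium may attack the methoxy-bearing ring without direction or degrade the bromoquinone, and chelation of ruthenium between the C4 carbonyl and the methoxy oxygen may stall turnover. Fallback (from 1, returning at 7): all four oxygens are placed by classical substitution and bromine comes last.
- 1 is O-methylated (Me2SO4, K2CO3, acetone) to 1,5-dimethoxynaphthalene F4.
- Bromination para to each methoxy group (N-bromosuccinimide, MeCN) gives 4,8-dibromo-1,5-dimethoxynaphthalene F5.
- NaOMe/CuI converts this into 1,4,5,8-tetramethoxynaphthalene F6.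
- (NH4)2Ce(NO3)6 oxidizes one ring to 5,8-dimethoxynaphthalene-1,4-dione F7.
- One equivalent of AlCl3 removes one chelated methyl group to give 5-hydroxy-8-methoxynaphthalene-1,4-dione F8.
- Br2 in acetic acid adds to give trans-2,3-dibromo-5-hydroxy-8-methoxy-2,3-dihydronaphthalene-1,4-dione F9 (racemic).
- Loss of HBr with NaOAc should leave bromine next to the hydrogen-bonded carbonyl, because the proton α to that carbonyl is the more acidic one; that product is 7.

Step 7. The first silylation may occur at the C4 hydroxyl, which cannot close the ring, leading to open-chain silyl triflates and oligomers; triol 8 may also be lost to air oxidation or keto tautomerization before it is capped. Fallback (from 7, returning at 9 and so at 10): the silicon bridge is attached before the third hydroxyl exists. The single hydroxyl of 7 is silylated with tBu2Si(H)OTf and 2,6-lutidine to 2-bromo-8-(di-tert-butylsilyloxy)-5-methoxynaphthalene-1,4-dione F10. Na2S2O4 reduction gives 2-bromo-8-(di-tert-butylsilyloxy)-5-methoxynaphthalene-1,4-diol F11. Catalytic B(C6F5)3 then couples the Si–H bond with the C1 hydroxyl, the only one within reach, with loss of H2, giving 9, which is silylated at C4 as in step 7.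

Step 14. On the free quinone, DMAP or the alkoxide may add to C3, the C8 phenol may be acylated in part, and the activated acid may lose its conjugation through a ketene. Fallback (from 18, returning at 22): the ester is made before the quinone. Carbinol 18, whose only free hydroxyl is at C1', is esterified with 21 (DCC, DMAP) to (1S)-1-[4-(tert-butyldimethylsilyloxy)-1,8-(di-tert-butylsilanediyldioxy)-5-methoxynaphthalen-2-yl]-4-methylpent-3-en-1-yl 3-methylbut-2-enoate F12. HF·pyridine/pyridine in THF under O2 frees (1S)-1-(1,4,8-trihydroxy-5-methoxynaphthalen-2-yl)-4-methylpent-3-en-1-yl 3-methylbut-2-enoate F13, which is oxidized as it forms (Ag2O added at the end) to 22. This order risks expulsion of the carboxylate from F13 through a quinone methide, which is why it is the fallback and not the main line.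

## Further compounds

F1 | step 11 | 4-methylpent-3-en-1-yl N,N-diisopropylcarbamate | CC(C)=CCCOC(=O)N(C(C)C)C(C)C
F2 | step 11 | (1R)-1-lithio-4-methylpent-3-en-1-yl N,N-diisopropylcarbamate | [Li][C@H](CC=C(C)C)OC(=O)N(C(C)C)C(C)C
F3 | step 11 | lithium boronate complex of 11 and F2 | [Li+].COc1ccc2O[Si](C(C)(C)C)(C(C)(C)C)Oc3c([B-]4([C@H](CC=C(C)C)OC(=O)N(C(C)C)C(C)C)OC(C)(C)C(C)(C)O4)cc(O[Si](C)(C)C(C)(C)C)c1c23
F4 | step 5 | 1,5-dimethoxynaphthalene | COc1cccc2c(OC)cccc12
F5 | step 5 | 4,8-dibromo-1,5-dimethoxynaphthalene | COc1ccc(Br)c2c(OC)ccc(Br)c12
F6 | step 5 | 1,4,5,8-tetramethoxynaphthalene | COc1ccc(OC)c2c(OC)ccc(OC)c12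
F7 | step 5 | 5,8-dimethoxynaphthalene-1,4-dione | COc1ccc(OC)c2c1C(=O)C=CC2=O
F8 | step 5 | 5-hydroxy-8-methoxynaphthalene-1,4-dione | COc1ccc(O)c2c1C(=O)C=CC2=O
F9 | step 5 | trans-2,3-dibromo-5-hydroxy-8-methoxy-2,3-dihydronaphthalene-1,4-dione (racemic, one enantiomer drawn) | COc1ccc(O)c2c1C(=O)[C@@H](Br)[C@H](Br)C2=O
F10 | step 7 | 2-bromo-8-(di-tert-butylsilyloxy)-5-methoxynaphthalene-1,4-dione | COc1ccc(O[SiH](C(C)(C)C)C(C)(C)C)c2c1C(=O)C=C(Br)C2=O
F11 | step 7 | 2-bromo-8-(di-tert-butylsilyloxy)-5-methoxynaphthalene-1,4-diol | COc1ccc(O[SiH](C(C)(C)C)C(C)(C)C)c2c(O)c(Br)cc(O)c12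
F12 | step 14 | (1S)-1-[4-(tert-butyldimethylsilyloxy)-1,8-(di-tert-butylsilanediyldioxy)-5-methoxynaphthalen-2-yl]-4-methylpent-3-en-1-yl 3-methylbut-2-enoate | COc1ccc2O[Si](C(C)(C)C)(C(C)(C)C)Oc3c([C@H](CC=C(C)C)OC(=O)C=C(C)C)cc(O[Si](C)(C)C(C)(C)C)c1c23
F13 | step 14 | (1S)-1-(1,4,8-trihydroxy-5-methoxynaphthalen-2-yl)-4-methylpent-3-en-1-yl 3-methylbut-2-enoate | COc1ccc(O)c2c(O)c([C@H](CC=C(C)C)OC(=O)C=C(C)C)cc(O)c12
A1 | alternative 1 | 1-[(1S)-1-(3-bromo-2,5-dimethoxyphenyl)-4-methylpent-3-enyloxy]-3-(furan-2-yloxy)-1,1,3,3-tetraisopropyldisiloxane | COc1cc([C@H](CC=C(C)C)O[Si](C(C)C)(C(C)C)O[Si](C(C)C)(C(C)C)Oc2ccco2)c(OC)c(Br)c1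
A2 | alternative 1 | (S)-1,4-dimethoxynaphthalen-5-ol whose C8 oxygen is linked through Si(iPr)2–O–Si(iPr)2 to the C1' oxygen of the C2 side chain | COc1cc2c(OC)c3c(ccc(O)c13)O[Si](C(C)C)(C(C)C)O[Si](C(C)C)(C(C)C)O[C@H]2CC=C(C)C
A3 | alternative 2 | (3S)-3-(tert-butyldimethylsilyloxy)-1-[2-(1-hydroxyprop-2-enyl)-3-methoxy-6-(triisopropylsilyloxy)phenyl]-6-methyl-2-methylidenehept-5-en-1-ol (carbinol epimers) | COc1ccc(O[Si](C(C)C)(C(C)C)C(C)C)c(C(O)C(=C)[C@H](CC=C(C)C)O[Si](C)(C)C(C)(C)C)c1C(O)C=C
A4 | alternative 2 | 2-[(1S)-1-(tert-butyldimethylsilyloxy)-4-methylpent-3-enyl]-5-methoxy-8-(triisopropylsilyloxy)-1,4-dihydronaphthalene-1,4-diol (carbinol epimers) | COc1ccc(O[Si](C(C)C)(C(C)C)C(C)C)c2c1C(O)C=C([C@H](CC=C(C)C)O[Si](C)(C)C(C)(C)C)C2O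
A5 | alternative 3 | pentacarbonyl{methoxy[2-methoxy-5-(triisopropylsilyloxy)phenyl]methylidene}chromium | COC(=[Cr](=C=O)(=C=O)(=C=O)(=C=O)=C=O)c1cc(O[Si](C(C)C)(C(C)C)C(C)C)ccc1OC
A6 | alternative 3 | (3S)-3-(tert-butyldimethylsilyloxy)-6-methylhept-5-en-1-yne | C#C[C@H](CC=C(C)C)O[Si](C)(C)C(C)(C)C
A7 | alternative 3 | 2-[(1S)-1-(tert-butyldimethylsilyloxy)-4-methylpent-3-enyl]-4,5-dimethoxy-8-(triisopropylsilyloxy)naphthalen-1-ol | COc1ccc(O[Si](C(C)C)(C(C)C)C(C)C)c2c(O)c([C@H](CC=C(C)C)O[Si](C)(C)C(C)(C)C)cc(OC)c12
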